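## Retrosynthetic overview

- Endgame: the target comes from a (2S)-2′-bromo-4-(phenylsulfanyl)flavan by Negishi prenylation at C2′, radical removal of the C4 sulfide and global desilylation.
- Key disconnection: C2–C3 and C4–C4a together. Ring C is built as a formal (4+2) adduct of an O-aryl oxocarbenium ion (C4a=C8a–O1=C2+) and phenyl vinyl sulfide (C3–C4), under a chiral Brønsted acid that sets C2.
- Enabling feature: O1 is an aryl ether oxygen on C8a whose ortho carbon C4a lies para to the C7 oxygen, and C2 is a benzylic carbon bearing O1 and the 4′-oxygenated ring B. C2 can therefore be ionised and C4a is the arene nucleophile.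
- Precursor: an α-pivaloyloxy benzyl aryl ether made from a ring A phenol (reverse prenyl by γ-selective Suzuki coupling on 4-bromoresorcinol) and a ring B/D aldehyde (from 6-bromoveratraldehyde; C3″ by Jacobsen–Katsuki epoxidation and hydride opening).
- Ring order: rings A and B are bought as arenes; ring D is closed first (propargyl ether Claisen/6π-electrocyclisation); ring C is closed last, in the key step.

Key step: step 13

Remark: flavan locants are used for rings A/C, primed locants for ring B and double-primed locants for ring D (O on C4′, C2″ = CMe2, C3″ = carbinol, C4″ = CH2 on C3′). The acetal carbon of the key-step precursor and C4 of the key-step product form as epimer mixtures and are written without configuration, because both centres are erased later. The antipode of the chiral acid in step 13 is fixed by a test reaction with both enantiomers.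

## Route

Step 1
Reactants: 1 4-bromobenzene-1,3-diol (4-bromoresorcinol)
Product: 2 4-bromo-1,3-bis(triisopropylsilyloxy)benzene
Conditions: TIPSCl (2.5 equiv), imidazole (5 equiv), DMF, rt to 50 °C
Reagents that add atoms: chlorotriisopropylsilane, CC(C)[Si](Cl)(C(C)C)C(C)C
Why: Imidazole-promoted silylation of both phenols; TIPS ethers should survive aqueous base, acid and organozinc reagents and leave with fluoride at the end.

Step 2
Reactants: 2 4-bromo-1,3-bis(triisopropylsilyloxy)benzene; 3 3-methylbut-2-enylboronic acid pinacol ester (prenylBpin)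
Product: 4 1-(2-methylbut-3-en-2-yl)-2,4-bis(triisopropylsilyloxy)benzene
Conditions: 3 (1.5 equiv), Pd(OAc)2 (3 mol %), γ-selective dialkylbiarylphosphine ligand (6 mol %), K3PO4 (3 equiv), THF/H2O, 40 °C
Reagents that add atoms: none
Why: γ-Selective allyl–aryl Suzuki–Miyaura coupling, in which SE2′ transmetalation puts palladium on the tertiary carbon and reductive elimination before σ–π–σ isomerisation should give the 1,1-dimethylallyl (reverse prenyl) arene.

Step 3
Reactants: 4 1-(2-methylbut-3-en-2-yl)-2,4-bis(triisopropylsilyloxy)benzene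
Product: 5 4-(2-methylbut-3-en-2-yl)-3-(triisopropylsilyloxy)phenol
Conditions: TBAF (1.05 equiv), AcOH (1.05 equiv), THF, −20 to 0 °C
Reagents that add atoms: none
Why: Fluoride desilylation should discriminate by sterics, since the silyl ether next to the quaternary carbon is shielded and the remote one (the future O1) is cleaved first.

Step 4
Reactants: 6 2-bromo-4,5-dimethoxybenzaldehyde (6-bromoveratraldehyde)
Product: 7 2-bromo-4,5-dihydroxybenzaldehyde
Conditions: BBr3 (3 equiv), CH2Cl2, −78 °C to rt; then H2O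
Reagents that add atoms: none
Why: Lewis acid cleavage of both aryl methyl ethers, done before any acid-sensitive group is present.

Step 5
Reactants: 7 2-bromo-4,5-dihydroxybenzaldehyde; 8 3-chloro-3-methylbut-1-yne
Product: 9 2-bromo-5-hydroxy-4-(2-methylbut-3-yn-2-yloxy)benzaldehyde
Conditions: K2CO3 (1.1 equiv), KI, CuI (5 mol %), DMF, 50 °C, N2
Reagents that add atoms: none
Why: Copper-assisted propargylic O-alkylation; with one equivalent of base only the more acidic C4 hydroxyl (para to the formyl group) is deprotonated and alkylated.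

Step 6
Reactants: 9 2-bromo-5-hydroxy-4-(2-methylbut-3-yn-2-yloxy)benzaldehyde
Product: 10 2-bromo-4-(2-methylbut-3-yn-2-yloxy)-5-(triisopropylsilyloxy)benzaldehyde
Conditions: TIPSCl (1.3 equiv), imidazole (2.5 equiv), DMF, rt
Reagents that add atoms: chlorotriisopropylsilane, CC(C)[Si](Cl)(C(C)C)C(C)C
Why: Standard silylation of the remaining phenol (the future C5′ hydroxyl), which must not interfere with the rearrangement, the epoxidation or the cationic key step.

Step 7
Reactants: 10 2-bromo-4-(2-methylbut-3-yn-2-yloxy)-5-(triisopropylsilyloxy)benzaldehyde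
Product: 11 5-bromo-2,2-dimethyl-8-(triisopropylsilyloxy)-2H-chromene-6-carbaldehyde
Conditions: N,N-diethylaniline, 190 °C
Reagents that add atoms: none
Why: Aryl propargyl ether Claisen rearrangement, 1,5-hydrogen shift and 6π-electrocyclisation close ring D at the only free ortho position (between the ether oxygen and the bromine-bearing carbon).

Step 8
Reactants: 11 5-bromo-2,2-dimethyl-8-(triisopropylsilyloxy)-2H-chromene-6-carbaldehyde
Product: 12 (3S,4S)-5-bromo-3,4-epoxy-2,2-dimethyl-8-(triisopropylsilyloxy)-3,4-dihydro-2H-chromene-6-carbaldehyde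
Conditions: (S,S)-(salen)MnCl [chloromanganese complex (trivalent manganese) of (S,S)-N,N′-bis(3,5-di-tert-butylsalicylidene)cyclohexane-1,2-diamine] (5 mol %), mCPBA (2 equiv), NMO (5 equiv), CH2Cl2, −78 °C
Reagents that add atoms: meta-chloroperoxybenzoic acid, O=C(OO)c1cccc(Cl)c1
Why: Jacobsen–Katsuki epoxidation of a 2,2-dimethylchromene, the best substrate class for this catalyst; the (S,S) complex is the antipode expected from the established facial model to give the (3S,4S)-oxide, and the anhydrous low-temperature protocol spares the aldehyde.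

Step 9
Reactants: 12 (3S,4S)-5-bromo-3,4-epoxy-2,2-dimethyl-8-(triisopropylsilyloxy)-3,4-dihydro-2H-chromene-6-carbaldehyde
Product: 13 (3S)-5-bromo-6-(hydroxymethyl)-2,2-dimethyl-8-(triisopropylsilyloxy)chroman-3-ol
Conditions: LiAlH4 (2 equiv), THF, 0 °C to rt
Reagents that add atoms: none
Why: Hydride opens the epoxide at the benzylic carbon (the other carbon is neopentyl), so the C3″–O bond and its configuration are kept; the aldehyde is reduced at the same time and restored in step 10.

Step 10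
Reactants: 13 (3S)-5-bromo-6-(hydroxymethyl)-2,2-dimethyl-8-(triisopropylsilyloxy)chroman-3-ol
Product: 14 (3S)-5-bromo-3-hydroxy-2,2-dimethyl-8-(triisopropylsilyloxy)chromane-6-carbaldehyde
Conditions: activated MnO2 (15 equiv), CH2Cl2, rt
Reagents that add atoms: none
Why: MnO2 oxidises only the benzylic alcohol and leaves the secondary aliphatic carbinol untouched.

Step 11
Reactants: 14 (3S)-5-bromo-3-hydroxy-2,2-dimethyl-8-(triisopropylsilyloxy)chromane-6-carbaldehyde
Product: 15 (3S)-5-bromo-3-(tert-butyldimethylsilyloxy)-2,2-dimethyl-8-(triisopropylsilyloxy)chromane-6-carbaldehyde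
Conditions: TBSOTf (1.3 equiv), 2,6-lutidine (2.5 equiv), CH2Cl2, −78 to 0 °C
Reagents that add atoms: tert-butyldimethylsilyl trifluoromethanesulfonate, CC(C)(C)[Si](C)(C)OS(=O)(=O)C(F)(F)F
Why: Silyl triflate protection of the hindered secondary alcohol, so that it is neither acylated in step 12 nor able to trap cations in step 13.

Step 12
Reactants: 15 (3S)-5-bromo-3-(tert-butyldimethylsilyloxy)-2,2-dimethyl-8-(triisopropylsilyloxy)chromane-6-carbaldehyde; 5 4-(2-methylbut-3-en-2-yl)-3-(triisopropylsilyloxy)phenol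
Product: 17 [(3S)-5-bromo-3-(tert-butyldimethylsilyloxy)-2,2-dimethyl-8-(triisopropylsilyloxy)chroman-6-yl][4-(2-methylbut-3-en-2-yl)-3-(triisopropylsilyloxy)phenoxy]methyl pivalate (both acetal epimers), via α-chlorobenzyl pivalate 16 (not isolated)
Conditions: PivCl (1.2 equiv), ZnCl2 (2 mol %), CH2Cl2, 0 °C; then 5, Cs2CO3 (2 equiv), MeCN, −20 to 0 °C; rapid filtration through basic alumina
Reagents that add atoms: pivaloyl chloride, CC(C)(C)C(=O)Cl
Why: Acyl chloride addition to the aldehyde gives the α-chloroalkyl ester, and the phenoxide displaces chloride (acyloxyalkyl ether formation as used for phenol prodrugs), which forms the O1–C2 bond under basic conditions where the resorcinol ring cannot be C-alkylated; the bulky pivaloyl group resists acyl transfer.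

Step 13
Reactants: 17 [(3S)-5-bromo-3-(tert-butyldimethylsilyloxy)-2,2-dimethyl-8-(triisopropylsilyloxy)chroman-6-yl][4-(2-methylbut-3-en-2-yl)-3-(triisopropylsilyloxy)phenoxy]methyl pivalate; 18 phenyl vinyl sulfide
Product: 19 (3S)-5-bromo-3-(tert-butyldimethylsilyloxy)-2,2-dimethyl-6-[(2S)-6-(2-methylbut-3-en-2-yl)-4-(phenylsulfanyl)-7-(triisopropylsilyloxy)chroman-2-yl]-8-(triisopropylsilyloxy)chromane (C4 epimers)
Conditions: chiral BINOL-derived N-triflyl imidodiphosphorimidate (IDPi) Brønsted acid (5 mol %), 18 (3 equiv), CH2Cl2, −60 °C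
Reagents that add atoms: none
Why: Proposed new method: protonation of the pivalate by the confined chiral acid expels pivalic acid and leaves the O-aryl oxocarbenium ion (C4a=C8a–O1=C2+, a cationic 2-oxadiene) paired with the chiral anion; the CH2 terminus of 18 adds to C2 (Prins-type step, C2–C3 bond), the thionium ion at C4 is captured by C4a in a 6-exo-trig Friedel–Crafts closure (C4–C4a bond), and loss of the C4a proton returns the acid, so ring C closes as a stepwise formal (4+2) cycloaddition. The closest known reactions are the SnCl4-promoted oxa-Povarov reaction of phenol-derived mixed acetals with alkenes (racemic), the Povarov reaction with vinyl sulfides and vinyl ethers, the chiral Brønsted acid-catalysed aza-Povarov reaction and IDPi-catalysed additions to oxocarbenium ions generated from α-acyloxy ethers; the new element is the enantioselective, acid-catalytic oxa variant with a vinyl sulfide. C2 is the only new stereocentre that is kept: both acetal epimers of 17 converge on the same planar cation, and the chiral counteranion shields one of its faces in the first C–C bond formation (catalyst control; the ring D stereocentre is too remote to interfere), while C4 forms as a mixture that is erased in step 15. Ionisation in the right direction is secured by the acyloxy group, which is more basic and a better leaving group than the aryloxy group and would give a less stabilised cation if the phenol left instead. Closure at C4a is secured because C4a is ortho to O1, para to the C7 silyloxy group and unhindered, whereas C8 lies between two oxygens and attack on ring B would need a strained five-membered closure. The C2′ bromine stands in for the prenyl group, whose alkene would otherwise trap the cation intramolecularly, and the monosubstituted reverse prenyl alkene is far less nucleophilic than 18.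

Step 14
Reactants: 19 (3S)-5-bromo-3-(tert-butyldimethylsilyloxy)-2,2-dimethyl-6-[(2S)-6-(2-methylbut-3-en-2-yl)-4-(phenylsulfanyl)-7-(triisopropylsilyloxy)chroman-2-yl]-8-(triisopropylsilyloxy)chromane; 20 1-bromo-3-methylbut-2-ene (prenyl bromide)
Product: 22 (3S)-3-(tert-butyldimethylsilyloxy)-2,2-dimethyl-5-(3-methylbut-2-enyl)-6-[(2S)-6-(2-methylbut-3-en-2-yl)-4-(phenylsulfanyl)-7-(triisopropylsilyloxy)chroman-2-yl]-8-(triisopropylsilyloxy)chromane, via prenylzinc bromide 21 (not isolated)
Conditions: 20 (3 equiv), Zn dust, LiCl, THF, rt; then 19, Pd(OAc)2 (5 mol %), CPhos-type dialkylbiarylphosphine (10 mol %), THF, rt to 40 °C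
Reagents that add atoms: none
Why: Negishi coupling, in which zerovalent palladium inserts into the hindered C2′–Br bond and reductive elimination from the less hindered primary σ-allyl isomer should give the linear prenyl arene; silyl ethers, the thioether and the terminal alkene are inert to the organozinc reagent.

Step 15
Reactants: 22 (3S)-3-(tert-butyldimethylsilyloxy)-2,2-dimethyl-5-(3-methylbut-2-enyl)-6-[(2S)-6-(2-methylbut-3-en-2-yl)-4-(phenylsulfanyl)-7-(triisopropylsilyloxy)chroman-2-yl]-8-(triisopropylsilyloxy)chromane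
Product: 23 (3S)-3-(tert-butyldimethylsilyloxy)-2,2-dimethyl-5-(3-methylbut-2-enyl)-6-[(2S)-6-(2-methylbut-3-en-2-yl)-7-(triisopropylsilyloxy)chroman-2-yl]-8-(triisopropylsilyloxy)chromane
Conditions: Bu3SnH (3 equiv), AIBN (0.2 equiv), toluene, 90 °C
Reagents that add atoms: none
Why: Radical desulfurisation, in which the stannyl radical cleaves the benzylic C4–S bond and the benzylic radical takes hydrogen from the tin hydride; the neutral conditions leave C2, both alkenes and the silyl ethers untouched, and both C4 epimers converge on the C4 methylene.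

Step 16
Reactants: 23 (3S)-3-(tert-butyldimethylsilyloxy)-2,2-dimethyl-5-(3-methylbut-2-enyl)-6-[(2S)-6-(2-methylbut-3-en-2-yl)-7-(triisopropylsilyloxy)chroman-2-yl]-8-(triisopropylsilyloxy)chromane
Product: 24 (3S)-6-[(2S)-7-hydroxy-6-(2-methylbut-3-en-2-yl)chroman-2-yl]-2,2-dimethyl-5-(3-methylbut-2-enyl)chromane-3,8-diol (CNP0323011.1)
Conditions: TBAF (6 equiv), AcOH (6 equiv), THF, rt to 45 °C, degassed
Reagents that add atoms: none
Why: Fluoride cleaves the two aryl triisopropylsilyl ethers and the secondary TBS ether; acetic acid buffering protects the electron-rich phenolates from air oxidation and avoids the acid that would cyclise the reverse prenyl phenol or ionise C2.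

## Compound list

1 | 4-bromobenzene-1,3-diol | Oc1ccc(Br)c(O)c1 | starting material
2 | 4-bromo-1,3-bis(triisopropylsilyloxy)benzene | CC(C)[Si](Oc1ccc(Br)c(O[Si](C(C)C)(C(C)C)C(C)C)c1)(C(C)C)C(C)C | intermediate
3 | 3-methylbut-2-enylboronic acid pinacol ester | CC(C)=CCB1OC(C)(C)C(C)(C)O1 | starting material
4 | 1-(2-methylbut-3-en-2-yl)-2,4-bis(triisopropylsilyloxy)benzene | C=CC(C)(C)c1ccc(O[Si](C(C)C)(C(C)C)C(C)C)cc1O[Si](C(C)C)(C(C)C)C(C)C | intermediate
5 | 4-(2-methylbut-3-en-2-yl)-3-(triisopropylsilyloxy)phenol | C=CC(C)(C)c1ccc(O)cc1O[Si](C(C)C)(C(C)C)C(C)C | intermediate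
6 | 2-bromo-4,5-dimethoxybenzaldehyde | COc1cc(C=O)c(Br)cc1OC | starting material
7 | 2-bromo-4,5-dihydroxybenzaldehyde | O=Cc1cc(O)c(O)cc1Br | intermediate
8 | 3-chloro-3-methylbut-1-yne | C#CC(C)(C)Cl | starting material
9 | 2-bromo-5-hydroxy-4-(2-methylbut-3-yn-2-yloxy)benzaldehyde | C#CC(C)(C)Oc1cc(Br)c(C=O)cc1O | intermediate
10 | 2-bromo-4-(2-methylbut-3-yn-2-yloxy)-5-(triisopropylsilyloxy)benzaldehyde | C#CC(C)(C)Oc1cc(Br)c(C=O)cc1O[Si](C(C)C)(C(C)C)C(C)C | intermediate
11 | 5-bromo-2,2-dimethyl-8-(triisopropylsilyloxy)-2H-chromene-6-carbaldehyde | O=Cc1cc(O[Si](C(C)C)(C(C)C)C(C)C)c2OC(C)(C)C=Cc2c1Br | intermediate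
12 | (3S,4S)-5-bromo-3,4-epoxy-2,2-dimethyl-8-(triisopropylsilyloxy)-3,4-dihydro-2H-chromene-6-carbaldehyde | O=Cc1cc(O[Si](C(C)C)(C(C)C)C(C)C)c2c(c1Br)[C@@H]1O[C@@H]1C(C)(C)O2 | intermediate
13 | (3S)-5-bromo-6-(hydroxymethyl)-2,2-dimethyl-8-(triisopropylsilyloxy)chroman-3-ol | OCc1cc(O[Si](C(C)C)(C(C)C)C(C)C)c2c(c1Br)C[C@H](O)C(C)(C)O2 | intermediate
14 | (3S)-5-bromo-3-hydroxy-2,2-dimethyl-8-(triisopropylsilyloxy)chromane-6-carbaldehyde | O=Cc1cc(O[Si](C(C)C)(C(C)C)C(C)C)c2c(c1Br)C[C@H](O)C(C)(C)O2 | intermediate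
15 | (3S)-5-bromo-3-(tert-butyldimethylsilyloxy)-2,2-dimethyl-8-(triisopropylsilyloxy)chromane-6-carbaldehyde | O=Cc1cc(O[Si](C(C)C)(C(C)C)C(C)C)c2c(c1Br)C[C@H](O[Si](C)(C)C(C)(C)C)C(C)(C)O2 | intermediate
16 | chloro[(3S)-5-bromo-3-(tert-butyldimethylsilyloxy)-2,2-dimethyl-8-(triisopropylsilyloxy)chroman-6-yl]methyl pivalate (epimers at the new carbon) | CC(C)(C)C(=O)OC(Cl)c1cc(O[Si](C(C)C)(C(C)C)C(C)C)c2c(c1Br)C[C@H](O[Si](C)(C)C(C)(C)C)C(C)(C)O2 | intermediate
17 | [(3S)-5-bromo-3-(tert-butyldimethylsilyloxy)-2,2-dimethyl-8-(triisopropylsilyloxy)chroman-6-yl][4-(2-methylbut-3-en-2-yl)-3-(triisopropylsilyloxy)phenoxy]methyl pivalate (both acetal epimers) | CC(C)(C)C(=O)OC(Oc1ccc(C(C)(C)C=C)c(O[Si](C(C)C)(C(C)C)C(C)C)c1)c1cc(O[Si](C(C)C)(C(C)C)C(C)C)c2c(c1Br)C[C@H](O[Si](C)(C)C(C)(C)C)C(C)(C)O2 | intermediate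
18 | phenyl vinyl sulfide | C=CSc1ccccc1 | starting material
19 | (3S)-5-bromo-3-(tert-butyldimethylsilyloxy)-2,2-dimethyl-6-[(2S)-6-(2-methylbut-3-en-2-yl)-4-(phenylsulfanyl)-7-(triisopropylsilyloxy)chroman-2-yl]-8-(triisopropylsilyloxy)chromane (C4 epimers) | C=CC(C)(C)c1cc2c(cc1O[Si](C(C)C)(C(C)C)C(C)C)O[C@H](c1cc(O[Si](C(C)C)(C(C)C)C(C)C)c3c(c1Br)C[C@H](O[Si](C)(C)C(C)(C)C)C(C)(C)O3)CC2Sc1ccccc1 | intermediate
20 | 1-bromo-3-methylbut-2-ene | CC(C)=CCBr | starting material
21 | 3-methylbut-2-enylzinc bromide | CC(C)=CC[Zn]Br | intermediate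
22 | (3S)-3-(tert-butyldimethylsilyloxy)-2,2-dimethyl-5-(3-methylbut-2-enyl)-6-[(2S)-6-(2-methylbut-3-en-2-yl)-4-(phenylsulfanyl)-7-(triisopropylsilyloxy)chroman-2-yl]-8-(triisopropylsilyloxy)chromane (C4 epimers) | C=CC(C)(C)c1cc2c(cc1O[Si](C(C)C)(C(C)C)C(C)C)O[C@H](c1cc(O[Si](C(C)C)(C(C)C)C(C)C)c3c(c1CC=C(C)C)C[C@H](O[Si](C)(C)C(C)(C)C)C(C)(C)O3)CC2Sc1ccccc1 | intermediate
23 | (3S)-3-(tert-butyldimethylsilyloxy)-2,2-dimethyl-5-(3-methylbut-2-enyl)-6-[(2S)-6-(2-methylbut-3-en-2-yl)-7-(triisopropylsilyloxy)chroman-2-yl]-8-(triisopropylsilyloxy)chromane | C=CC(C)(C)c1cc2c(cc1O[Si](C(C)C)(C(C)C)C(C)C)O[C@H](c1cc(O[Si](C(C)C)(C(C)C)C(C)C)c3c(c1CC=C(C)C)C[C@H](O[Si](C)(C)C(C)(C)C)C(C)(C)O3)CC2 | intermediate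
24 | (3S)-6-[(2S)-7-hydroxy-6-(2-methylbut-3-en-2-yl)chroman-2-yl]-2,2-dimethyl-5-(3-methylbut-2-enyl)chromane-3,8-diol | C=CC(C)(C)c1cc2c(cc1O)O[C@H](c1cc(O)c3c(c1CC=C(C)C)C[C@H](O)C(C)(C)O3)CC2 | target

## Step count and risks

Total step count: 16. Longest linear sequence: 13 steps (steps 4 to 16).

**Step 13 (the proposed enantioselective oxa-Povarov reaction).** What may go wrong: poor facial discrimination of the oxocarbenium ion pair, acid-initiated oligomerisation of the vinyl sulfide, or interruption of the cascade before ring closure. The fallback uses only known chemistry, sets out from 5 and 15 and comes back to the route at 23. Ortho-iodination of 5 (N-iodosuccinimide, MeCN, 0 °C) should give 2-iodo-4-(2-methylbut-3-en-2-yl)-5-(triisopropylsilyloxy)phenol F1. Vinylmagnesium bromide adds to 15 to give the allylic alcohol 1-[(3S)-5-bromo-3-(tert-butyldimethylsilyloxy)-2,2-dimethyl-8-(triisopropylsilyloxy)chroman-6-yl]prop-2-en-1-ol F2. A Heck reaction of F1 with F2 (Pd(OAc)2, NaHCO3, Bu4NCl, DMF, 50 °C; the iodide reacts before the hindered bromide) arylates the alkene terminus and, after β-hydride elimination towards the carbinol and tautomerisation, should give the ketone 1-[(3S)-5-bromo-3-(tert-butyldimethylsilyloxy)-2,2-dimethyl-8-(triisopropylsilyloxy)chroman-6-yl]-3-[2-hydroxy-5-(2-methylbut-3-en-2-yl)-4-(triisopropylsilyloxy)phenyl]propan-1-one F3. Noyori transfer hydrogenation (RuCl[(R,R)-TsDPEN](p-cymene), HCO2H/Et3N) should give the corresponding (1R)-propan-1-ol F4. Mitsunobu cyclisation (PPh3, DIAD, THF) closes ring C with inversion to (3S)-5-bromo-3-(tert-butyldimethylsilyloxy)-2,2-dimethyl-6-[(2S)-6-(2-methylbut-3-en-2-yl)-7-(triisopropylsilyloxy)chroman-2-yl]-8-(triisopropylsilyloxy)chromane F5. Negishi coupling of F5 with 21 under the conditions of step 14 gives 23.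

**Step 12 (assembly of the α-pivaloyloxy ether).** What may go wrong: reversion of the α-chloro ester to aldehyde and acyl chloride with acyl transfer to the phenoxide, or ionisation and hydrolysis of 17 during isolation. The fallback gives up the acyloxy leaving group and the catalytic mode together; it sets out from 15 and 5 and comes back at 19. Acetalisation of 15 (HC(OMe)3, MeOH, PPTS) gives the dimethyl acetal (3S)-5-bromo-3-(tert-butyldimethylsilyloxy)-6-(dimethoxymethyl)-2,2-dimethyl-8-(triisopropylsilyloxy)chromane F6. Acetyl chloride with catalytic ZnCl2 converts it into the α-chloro methyl ether (3S)-5-bromo-3-(tert-butyldimethylsilyloxy)-6-[chloro(methoxy)methyl]-2,2-dimethyl-8-(triisopropylsilyloxy)chromane F7, which is used in solution. Phenol 5 and iPr2NEt then give the mixed acetal (3S)-5-bromo-3-(tert-butyldimethylsilyloxy)-6-{methoxy[4-(2-methylbut-3-en-2-yl)-3-(triisopropylsilyloxy)phenoxy]methyl}-2,2-dimethyl-8-(triisopropylsilyloxy)chromane F8. The stoichiometric SnCl4-promoted oxa-Povarov reaction of F8 with 18 (CH2Cl2, −78 °C) should give 19 together with its (2R) epimer F9. Because ring D carries a fixed stereocentre these are diastereomers, and they are separated by chromatography.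

**Step 14 (prenylation of the doubly ortho-substituted bromide).** What may go wrong: slow oxidative addition, catalyst inhibition by the thioether, allyl transposition to the branched isomer, or protodebromination. The fallback builds the prenyl group in two stages; it sets out from 19 and comes back at 23. Stille coupling with allyltributylstannane (Pd(PPh3)4, toluene, 100 °C) gives the allyl compound (3S)-5-allyl-3-(tert-butyldimethylsilyloxy)-2,2-dimethyl-6-[(2S)-6-(2-methylbut-3-en-2-yl)-4-(phenylsulfanyl)-7-(triisopropylsilyloxy)chroman-2-yl]-8-(triisopropylsilyloxy)chromane F10. Desulfurisation as in step 15 gives (3S)-5-allyl-3-(tert-butyldimethylsilyloxy)-2,2-dimethyl-6-[(2S)-6-(2-methylbut-3-en-2-yl)-7-(triisopropylsilyloxy)chroman-2-yl]-8-(triisopropylsilyloxy)chromane F11. Cross-metathesis with 2-methylbut-2-ene (second-generation Grubbs catalyst, CH2Cl2, 40 °C) converts the allyl group into the prenyl group of 23; the reverse prenyl vinyl group, which sits on a quaternary carbon, should react much more slowly.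

## Further compounds

F1 | step 13 | 2-iodo-4-(2-methylbut-3-en-2-yl)-5-(triisopropylsilyloxy)phenol | C=CC(C)(C)c1cc(I)c(O)cc1O[Si](C(C)C)(C(C)C)C(C)C
F2 | step 13 | 1-[(3S)-5-bromo-3-(tert-butyldimethylsilyloxy)-2,2-dimethyl-8-(triisopropylsilyloxy)chroman-6-yl]prop-2-en-1-ol (carbinol epimers) | C=CC(O)c1cc(O[Si](C(C)C)(C(C)C)C(C)C)c2c(c1Br)C[C@H](O[Si](C)(C)C(C)(C)C)C(C)(C)O2
F3 | step 13 | 1-[(3S)-5-bromo-3-(tert-butyldimethylsilyloxy)-2,2-dimethyl-8-(triisopropylsilyloxy)chroman-6-yl]-3-[2-hydroxy-5-(2-methylbut-3-en-2-yl)-4-(triisopropylsilyloxy)phenyl]propan-1-one | O=C(CCc1cc(C(C)(C)C=C)c(O[Si](C(C)C)(C(C)C)C(C)C)cc1O)c1cc(O[Si](C(C)C)(C(C)C)C(C)C)c2c(c1Br)C[C@H](O[Si](C)(C)C(C)(C)C)C(C)(C)O2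
F4 | step 13 | (1R)-1-[(3S)-5-bromo-3-(tert-butyldimethylsilyloxy)-2,2-dimethyl-8-(triisopropylsilyloxy)chroman-6-yl]-3-[2-hydroxy-5-(2-methylbut-3-en-2-yl)-4-(triisopropylsilyloxy)phenyl]propan-1-ol | O[C@H](CCc1cc(C(C)(C)C=C)c(O[Si](C(C)C)(C(C)C)C(C)C)cc1O)c1cc(O[Si](C(C)C)(C(C)C)C(C)C)c2c(c1Br)C[C@H](O[Si](C)(C)C(C)(C)C)C(C)(C)O2
F5 | step 13 | (3S)-5-bromo-3-(tert-butyldimethylsilyloxy)-2,2-dimethyl-6-[(2S)-6-(2-methylbut-3-en-2-yl)-7-(triisopropylsilyloxy)chroman-2-yl]-8-(triisopropylsilyloxy)chromane | C=CC(C)(C)c1cc2c(cc1O[Si](C(C)C)(C(C)C)C(C)C)O[C@H](c1cc(O[Si](C(C)C)(C(C)C)C(C)C)c3c(c1Br)C[C@H](O[Si](C)(C)C(C)(C)C)C(C)(C)O3)CC2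
F6 | step 12 | (3S)-5-bromo-3-(tert-butyldimethylsilyloxy)-6-(dimethoxymethyl)-2,2-dimethyl-8-(triisopropylsilyloxy)chromane | COC(OC)c1cc(O[Si](C(C)C)(C(C)C)C(C)C)c2c(c1Br)C[C@H](O[Si](C)(C)C(C)(C)C)C(C)(C)O2
F7 | step 12 | (3S)-5-bromo-3-(tert-butyldimethylsilyloxy)-6-[chloro(methoxy)methyl]-2,2-dimethyl-8-(triisopropylsilyloxy)chromane | COC(Cl)c1cc(O[Si](C(C)C)(C(C)C)C(C)C)c2c(c1Br)C[C@H](O[Si](C)(C)C(C)(C)C)C(C)(C)O2
F8 | step 12 | (3S)-5-bromo-3-(tert-butyldimethylsilyloxy)-6-{methoxy[4-(2-methylbut-3-en-2-yl)-3-(triisopropylsilyloxy)phenoxy]methyl}-2,2-dimethyl-8-(triisopropylsilyloxy)chromane | COC(Oc1ccc(C(C)(C)C=C)c(O[Si](C(C)C)(C(C)C)C(C)C)c1)c1cc(O[Si](C(C)C)(C(C)C)C(C)C)c2c(c1Br)C[C@H](O[Si](C)(C)C(C)(C)C)C(C)(C)O2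
F9 | step 12 | (2R) epimer of 19: (3S)-5-bromo-3-(tert-butyldimethylsilyloxy)-2,2-dimethyl-6-[(2R)-6-(2-methylbut-3-en-2-yl)-4-(phenylsulfanyl)-7-(triisopropylsilyloxy)chroman-2-yl]-8-(triisopropylsilyloxy)chromane | C=CC(C)(C)c1cc2c(cc1O[Si](C(C)C)(C(C)C)C(C)C)O[C@@H](c1cc(O[Si](C(C)C)(C(C)C)C(C)C)c3c(c1Br)C[C@H](O[Si](C)(C)C(C)(C)C)C(C)(C)O3)CC2Sc1ccccc1
F10 | step 14 | (3S)-5-allyl-3-(tert-butyldimethylsilyloxy)-2,2-dimethyl-6-[(2S)-6-(2-methylbut-3-en-2-yl)-4-(phenylsulfanyl)-7-(triisopropylsilyloxy)chroman-2-yl]-8-(triisopropylsilyloxy)chromane | C=CC(C)(C)c1cc2c(cc1O[Si](C(C)C)(C(C)C)C(C)C)O[C@H](c1cc(O[Si](C(C)C)(C(C)C)C(C)C)c3c(c1CC=C)C[C@H](O[Si](C)(C)C(C)(C)C)C(C)(C)O3)CC2Sc1ccccc1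
F11 | step 14 | (3S)-5-allyl-3-(tert-butyldimethylsilyloxy)-2,2-dimethyl-6-[(2S)-6-(2-methylbut-3-en-2-yl)-7-(triisopropylsilyloxy)chroman-2-yl]-8-(triisopropylsilyloxy)chromane | C=CC(C)(C)c1cc2c(cc1O[Si](C(C)C)(C(C)C)C(C)C)O[C@H](c1cc(O[Si](C(C)C)(C(C)C)C(C)C)c3c(c1CC=C)C[C@H](O[Si](C)(C)C(C)(C)C)C(C)(C)O3)CC2
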